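**Strategy.** The 11-membered ring is made by fragmentation, not by macrocyclisation. Its ketone carbon and lactam carbonyl carbon are the two ends of a C=C bond in the precursor, a bicyclic enamine in which a cyclohexene (carrying the four contiguous ring stereocentres) and the pyrroline are fused. In one flask a cyclic ketimine is alkylated at nitrogen by its own 4-chlorobutyl chain, which forms the N–CH2 bond and a seven-membered azepine; the iminium ion tautomerises to the enamine, and singlet oxygen cleaves the C=C bond, merging the six- and seven-membered rings into the keto-lactam. L-Tyrosine supplies the only purchased stereocentre; its carboxyl group steers two anodic oxidations and is then excised.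

Key step: step 10

Assumption: the catalogue number is taken to mean exactly the stereoisomer written in the SMILES string. Intermediates 3–13 use hydroindole numbering (N1, C2, C3, C3a, C4–C7, C7a); the configuration at C7 of 6–14 is inconsequential because that carbon becomes the ketone carbon.

**Step 1**
Reactants: 1 (tert-butyl N-Boc-L-tyrosinate)
Product: 3 cis-fused hydroindolenone (2S,3aR,7aR), via para-quinol 2 (not isolated)
Conditions: PhI(OAc)2, MeCN/H2O, 0 °C; then NaHCO3, MeOH, 40 °C
Reagents that add atoms: water (O)
Why: Hypervalent-iodine oxidative dearomatisation with water capture gives the para-quinol, and a reversible 5-exo-trig intramolecular aza-Michael addition of the carbamate then selects one of the two diastereotopic enones, giving the cis-fused bicycle with the ester on the convex face, so that the purchased stereocentre sets C3a and C7a.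

**Step 2**
Reactants: 3 (hydroindolenone)
Product: 4 tertiary triethylsilyl ether
Conditions: TESOTf, 2,6-lutidine, CH2Cl2, −78 °C
Reagents that add atoms: triethylsilyl trifluoromethanesulfonate (CC[Si](CC)(CC)OS(=O)(=O)C(F)(F)F)
Why: Silylation of the tertiary alcohol with a silyl triflate and a hindered pyridine base masks it against alkoxide chemistry in the two enolate steps and against a competing Claisen rearrangement.

**Step 3**
Reactants: 4 (silyl ether) and 5 (1-chloro-4-iodobutane)
Product: 6 C7-(4-chlorobutyl) enone (7R)
Conditions: lithium diisopropylamide, THF, −78 °C; then 5, DMPU, −78 to −30 °C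
Reagents that add atoms: none
Why: Enolate alkylation: kinetic deprotonation at the only enolisable position gives the cross-conjugated lithium dienolate, which the iodide terminus should alkylate on the convex face, anti to the pseudo-axial C7a–N bond.

**Step 4**
Reactants: 6 (alkylated enone)
Product: 7 allylic alcohol (6R)
Conditions: NaBH4, CeCl3·7H2O, MeOH, −40 °C
Reagents that add atoms: none
Why: Luche 1,2-reduction, in which axial hydride delivery on the convex face (syn to H-7a, with the new chain pseudo-equatorial) should place the C6–O bond on the face of the pyrrolidine ring.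

**Step 5**
Reactants: 7 (allylic alcohol) and 8 (N,N-dimethylacetamide dimethyl acetal)
Product: 9 γ,δ-unsaturated dimethylamide (4S)
Conditions: xylenes, 135 °C
Reagents that add atoms: none
Why: Eschenmoser–Claisen rearrangement, whose suprafacial [3,3] shift transfers the C6–O configuration to the new C4–C bond on the same face, trans to the silyloxy group, and moves the alkene to C5=C6.

**Step 6**
Reactants: 9 (unsaturated amide)
Product: 10 iodo lactone (5R,6R)
Conditions: I2, NaHCO3, THF/H2O, 0 °C
Reagents that add atoms: iodine (II); water (O)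
Why: Iodolactonisation of the γ,δ-unsaturated amide: the tethered amide oxygen can reach only C5 and only from the face of its own side chain (5-exo), so the iodonium ion sits on the opposite face and hydrolysis of the iminium lactone should give the cis-fused lactone with a trans-diaxial iodide at C6.

**Step 7**
Reactants: 10 (iodo lactone)
Product: 11 C6-ethyl lactone (6R)
Conditions: Ni(cod)2 (cat.), 2,6-bis[(4S)-4-sec-butyl-4,5-dihydrooxazol-2-yl]pyridine (cat.), EtZnBr, DMA, 23 °C
Reagents that add atoms: ethylzinc bromide (CC[Zn]Br)
Why: Nickel-catalysed Negishi alkyl–alkyl coupling of a secondary iodide runs through the C6 radical, and bond formation on the face anti to the axial lactone oxygen should place the ethyl group trans to it; the same radical pathway serves β-acyloxy glycosyl halides, which argues against loss of the carboxylate.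

**Step 8**
Reactants: 11 (ethyl lactone)
Product: 12 α-methyl lactone (S at the lactone α-carbon)
Conditions: LiN(SiMe3)2, THF, −78 °C; then MeI
Reagents that add atoms: iodomethane (CI)
Why: Enolate alkylation: kinetic enolisation of the unhindered lactone methylene (the ester α-hydrogen is tertiary and shielded by the Boc group) and methylation on the convex face of the cis-fused lactone, trans to C3a, should set the last ring stereocentre.

**Step 9**
Reactants: 12 (methyl lactone)
Product: 13 C7a-methoxy N,O-acetal
Conditions: graphite anode and cathode, undivided cell, Et4NOTs, MeOH, 0 °C, constant current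
Reagents that add atoms: methanol (CO)
Why: Shono anodic α-methoxylation of the carbamate: as in proline esters, the α-carbon bearing the ester is deactivated, so the N-acyliminium ion should form at the ring-fusion C7a–H and be trapped by methanol from the convex face (this configuration does not matter).

**Step 10**
Reactants: 13 (N,O-acetal)
Product: 17 macrocyclic keto-lactam acid, via cyclic imine 14 (not isolated), via tricyclic enamine 15 (not isolated), via dioxetane 16 (not isolated)
Conditions: TFA/CH2Cl2/H2O, 0 to 23 °C, evaporate; NaHCO3, NaI (cat.), MeCN, 65 °C; then O2, methylene blue (cat.), visible light, −20 to 23 °C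
Reagents that add atoms: dioxygen (O=O)
Why: After acidolysis of the Boc, tert-butyl and silyl groups and of the N,O-acetal, the liberated 1-pyrroline 14 is alkylated at nitrogen by its own primary halide (Finkelstein-assisted Menshutkin reaction, 7-exo-tet), which forms the N–CH2 bond and the azepine ring; the iminium ion can lose a proton only from the chain-bearing carbon, because the other α-carbon is the quaternary carbinol carbon, so the tetrasubstituted enamine 15 should form regiospecifically. Singlet oxygen then adds across the electron-rich enamine C=C bond in a (2+2) sense, and the 1,2-dioxetane 16 cleaves to the lactam carbonyl and the ketone, which turns the fused seven- and six-membered rings into the 11-membered ring. The closest known reactions are the intramolecular N-alkylation of cyclic ketimines to bicyclic endocyclic enamines and the oxidative cleavage of bicyclic enamines to medium-ring keto lactams. No stereocentre is created; the centre at the chain-bearing carbon is erased, and the ethyl-bearing centre next to the new ketone is untouched because the cleavage is neutral. The step needs N-alkylation of the imine over C-alkylation and over O-alkylation of the carboxylate, which the absence of strong base, the hindered tertiary α-carbon and the seven- versus ten-membered ring sizes should secure, and it needs (2+2) over ene reactivity of singlet oxygen, which the amino substituent on the alkene secures.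

**Step 11**
Reactants: 17 (macrocyclic keto-lactam acid)
Product: 18 5-methoxy lactam (both epimers at the methoxy carbon)
Conditions: graphite electrodes, undivided cell, Et3N (0.2 equiv), MeOH, 0 °C, constant current
Reagents that add atoms: methanol (CO)
Why: Hofer–Moest (non-Kolbe) anodic decarboxylation of the N-acyl α-amino acid gives the N-acyliminium ion, which methanol traps as the N,O-acetal; the tyrosine stereocentre is erased on purpose and reset in the next step.

**Step 12**
Reactants: 18 (5-methoxy lactam) and 19 (3-methylfuran-2(5H)-one)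
Product: 21 butenolide lactam, via silyloxyfuran 20 (not isolated)
Conditions: 19, TIPSOTf (1.3 equiv), Et3N (1.1 equiv), CH2Cl2, 0 °C; then 18, −78 to −40 °C
Reagents that add atoms: none
Why: Vinylogous Mannich reaction: the silyloxyfuran attacks the N-acyliminium ion through its γ-carbon on the lactam face opposite the macrocyclic ring carbon at the quaternary centre (cis to the small hydroxyl), and the open transition state of 2-silyloxyfurans with cyclic N-acyliminium ions favours the threo arrangement, which together should set both new stereocentres.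

**Step 13**
Reactants: 21 (butenolide lactam)
Product: 22 CNP0221273.1 (target)
Conditions: H2 (1 atm), Rh/Al2O3, EtOAc, 23 °C
Reagents that add atoms: none
Why: Heterogeneous hydrogenation of the α-methyl butenolide adds hydrogen to the face opposite the γ-substituent and should give the cis-2,4-disubstituted lactone, while the ketone, lactam and saturated lactone are inert.

**Compound list**

1 | tert-butyl N-(tert-butoxycarbonyl)-L-tyrosinate | CC(C)(C)OC(=O)N[C@@H](Cc1ccc(O)cc1)C(=O)OC(C)(C)C | starting material
2 | para-quinol: tert-butyl (2S)-2-(Boc-amino)-3-(1-hydroxy-4-oxocyclohexa-2,5-dien-1-yl)propanoate | CC(C)(C)OC(=O)N[C@@H](CC1(O)C=CC(=O)C=C1)C(=O)OC(C)(C)C | intermediate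
3 | di-tert-butyl (2S,3aR,7aR)-3a-hydroxy-6-oxo-2,3,3a,6,7,7a-hexahydro-1H-indole-1,2-dicarboxylate | CC(C)(C)OC(=O)N1[C@H](C(=O)OC(C)(C)C)C[C@@]2(O)C=CC(=O)C[C@@H]12 | intermediate
4 | di-tert-butyl (2S,3aR,7aR)-6-oxo-3a-(triethylsilyloxy)-2,3,3a,6,7,7a-hexahydro-1H-indole-1,2-dicarboxylate | CC(C)(C)OC(=O)N1[C@H](C(=O)OC(C)(C)C)C[C@@]2(O[Si](CC)(CC)CC)C=CC(=O)C[C@@H]12 | intermediate
5 | 1-chloro-4-iodobutane | ClCCCCI | starting material
6 | di-tert-butyl (2S,3aR,7R,7aR)-7-(4-chlorobutyl)-6-oxo-3a-(triethylsilyloxy)-2,3,3a,6,7,7a-hexahydro-1H-indole-1,2-dicarboxylate | CC(C)(C)OC(=O)N1[C@H](C(=O)OC(C)(C)C)C[C@@]2(O[Si](CC)(CC)CC)C=CC(=O)[C@H](CCCCCl)[C@@H]12 | intermediate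
7 | di-tert-butyl (2S,3aR,6R,7R,7aR)-7-(4-chlorobutyl)-6-hydroxy-3a-(triethylsilyloxy)-2,3,3a,6,7,7a-hexahydro-1H-indole-1,2-dicarboxylate | CC(C)(C)OC(=O)N1[C@H](C(=O)OC(C)(C)C)C[C@@]2(O[Si](CC)(CC)CC)C=C[C@@H](O)[C@H](CCCCCl)[C@@H]12 | intermediate
8 | 1,1-dimethoxy-N,N-dimethylethanamine (N,N-dimethylacetamide dimethyl acetal) | COC(C)(OC)N(C)C | starting material
9 | di-tert-butyl (2S,3aR,4S,7S,7aR)-7-(4-chlorobutyl)-4-[2-(dimethylamino)-2-oxoethyl]-3a-(triethylsilyloxy)-2,3,3a,4,7,7a-hexahydro-1H-indole-1,2-dicarboxylate | CC(C)(C)OC(=O)N1[C@H](C(=O)OC(C)(C)C)C[C@@]2(O[Si](CC)(CC)CC)[C@@H](CC(=O)N(C)C)C=C[C@H](CCCCCl)[C@@H]12 | intermediate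
10 | iodo lactone: di-tert-butyl octahydroindole-1,2-dicarboxylate (2S,3aR,4S,5R,6R,7R,7aR) with 3a-OSiEt3, 6-iodo, 7-(4-chlorobutyl) and a cis-fused γ-lactone C4–CH2–C(=O)–O–C5 | CC(C)(C)OC(=O)N1[C@H](C(=O)OC(C)(C)C)C[C@@]2(O[Si](CC)(CC)CC)[C@H]3CC(=O)O[C@H]3[C@H](I)[C@H](CCCCCl)[C@@H]12 | intermediate
11 | ethyl lactone: as 10 with 6-ethyl in place of iodine (2S,3aR,4S,5S,6R,7S,7aR) | CC(C)(C)OC(=O)N1[C@H](C(=O)OC(C)(C)C)C[C@@]2(O[Si](CC)(CC)CC)[C@H]3CC(=O)O[C@H]3[C@H](CC)[C@H](CCCCCl)[C@@H]12 | intermediate
12 | methyl lactone: as 11 with an (S)-methyl group on the lactone α-carbon, trans to C3a | CC(C)(C)OC(=O)N1[C@H](C(=O)OC(C)(C)C)C[C@@]2(O[Si](CC)(CC)CC)[C@H]3[C@H](C)C(=O)O[C@H]3[C@H](CC)[C@H](CCCCCl)[C@@H]12 | intermediate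
13 | N,O-acetal: as 12 with a 7a-methoxy group (7aS, cis to the silyloxy group) | CC(C)(C)OC(=O)N1[C@H](C(=O)OC(C)(C)C)C[C@@]2(O[Si](CC)(CC)CC)[C@H]3[C@H](C)C(=O)O[C@H]3[C@H](CC)[C@H](CCCCCl)[C@@]12OC | intermediate
14 | cyclic imine acid: 1-pyrroline (C7a=N) with free 3a-OH, 2-CO2H, 7-(4-chlorobutyl), fused methyl lactone | OC(=O)[C@@H]1C[C@@]2(O)[C@H]3[C@H](C)C(=O)O[C@H]3[C@H](CC)[C@H](CCCCCl)C2=N1 | intermediate
15 | tricyclic enamine acid: azepine closed between N and the chain terminus, C7=C7a enamine | OC(=O)[C@@H]1C[C@@]2(O)[C@H]3[C@H](C)C(=O)O[C@H]3[C@H](CC)C4=C2N1CCCC4 | intermediate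
16 | 1,2-dioxetane across the former enamine C=C bond (cis; the face is assumed and has no consequence) | OC(=O)[C@@H]1C[C@@]2(O)[C@H]3[C@H](C)C(=O)O[C@H]3[C@H](CC)[C@@]45OO[C@]25N1CCCC4 | intermediate
17 | macrocyclic keto-lactam acid: the target with CO2H (S) in place of the appended butyrolactone on the pyrrolidinone carbon next to nitrogen | CC[C@@H]1C(=O)CCCCN2C(=O)[C@@](O)(C[C@H]2C(=O)O)[C@@H]2[C@H]1OC(=O)[C@H]2C | intermediate
18 | 5-methoxy lactam: 17 with OMe in place of CO2H, both epimers at that carbon | CC[C@@H]1C(=O)CCCCN2C(=O)[C@@](O)(CC2OC)[C@@H]2[C@H]1OC(=O)[C@H]2C | intermediate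
19 | 3-methylfuran-2(5H)-one | CC1=CCOC1=O | starting material
20 | 3-methyl-2-(triisopropylsilyloxy)furan | CC1=C(O[Si](C(C)C)(C(C)C)C(C)C)OC=C1 | intermediate
21 | butenolide lactam: the target with a C=C bond between the α-methyl carbon and the β-carbon of the appended lactone (γ-carbon S) | CC[C@@H]1C(=O)CCCCN2C(=O)[C@@](O)(C[C@H]2[C@@H]2C=C(C)C(=O)O2)[C@@H]2[C@H]1OC(=O)[C@H]2C | intermediate
22 | CNP0221273.1 | CC[C@@H]1C(=O)CCCCN2C(=O)[C@@](O)(C[C@H]2[C@@H]2C[C@H](C)C(=O)O2)[C@@H]2[C@H]1OC(=O)[C@H]2C | target

**Totals.** Total step count: 13. Longest linear sequence: 13 steps (1 to 22).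

**Steps most likely to fail**

Step 10. The ketimine may be alkylated at carbon through its enamine tautomer (5-exo closure to a spirocyclopentane) faster than at nitrogen, the seven-membered closure may be slow, or the enamine may be over-oxidised. The fallback reverses the order of cleavage and N–C bond formation. From 13, loss of methanol (pyridinium p-toluenesulfonate, toluene, 60 °C) would give the ene-carbamate F1. Ozonolysis (O3, CH2Cl2/MeOH, −78 °C; Me2S) would cleave its C=C bond to the N-Boc imide ketone F2. TFA/CH2Cl2/H2O would give the NH-lactam acid F3. The N–CH2 bond would then be made by direct closure of the 11-membered ring (NaI, Cs2CO3, DMF, high dilution, 50 °C), which comes back to the route at 17.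

Step 9. Anodic oxidation at the hindered ring-fusion C–H may be slow, or electron transfer may be followed by proton loss elsewhere. The fallback is a chemical C–H hydroxylation. From 12, RuCl3 (cat.) and NaIO4 in EtOAc/MeCN/H2O would hydroxylate the same position, and the hemiaminal would open to the keto carbamate F4. Under the acid conditions of step 10, F4 loses its protecting groups and condenses to the same imine, so the route is rejoined at 14.

Step 7. Reductive β-elimination of iodide and the anti-periplanar lactone carboxylate (the reverse of step 6), or halogen–zinc exchange followed by the same elimination, may outrun C–C coupling. The fallback is a tin-mediated radical chain. From 10, Giese addition of the C6 radical to phenyl vinyl sulfone (Bu3SnH, AIBN, benzene, 80 °C) would give the sulfone F5. Desulfonylation with sodium amalgam (Na/Hg, Na2HPO4, MeOH, −20 °C) would return to the route at 11.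

**Further compounds**

F1 | step 10 | ene-carbamate: 12 with a C7=C7a double bond | CC(C)(C)OC(=O)N1[C@H](C(=O)OC(C)(C)C)C[C@@]2(O[Si](CC)(CC)CC)[C@H]3[C@H](C)C(=O)O[C@H]3[C@H](CC)C(CCCCCl)=C12
F2 | step 10 | N-Boc imide ketone: N-Boc pyrrolidin-2-one carrying the silyloxy quaternary carbon, with the former ring opened to a 6-chloro-1-oxohexyl ketone | CC(C)(C)OC(=O)N1[C@H](C(=O)OC(C)(C)C)C[C@@](O[Si](CC)(CC)CC)([C@H]2[C@H](C)C(=O)O[C@H]2[C@H](CC)C(=O)CCCCCl)C1=O
F3 | step 10 | NH-lactam acid: F2 without Boc, tert-butyl and silyl groups | OC(=O)[C@@H]1C[C@@](O)([C@H]2[C@H](C)C(=O)O[C@H]2[C@H](CC)C(=O)CCCCCl)C(=O)N1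
F4 | step 9 | keto carbamate: ring-opened cyclohexanone with an acyclic Boc-amino tert-butyl ester side chain | CC(C)(C)OC(=O)N[C@@H](C[C@@]1(O[Si](CC)(CC)CC)[C@H]2[C@H](C)C(=O)O[C@H]2[C@H](CC)[C@H](CCCCCl)C1=O)C(=O)OC(C)(C)C
F5 | step 7 | sulfone: 10 with 2-(phenylsulfonyl)ethyl in place of iodine | CC(C)(C)OC(=O)N1[C@H](C(=O)OC(C)(C)C)C[C@@]2(O[Si](CC)(CC)CC)[C@H]3CC(=O)O[C@H]3[C@H](CCS(=O)(=O)c4ccccc4)[C@H](CCCCCl)[C@@H]12
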